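**Retrosynthetic overview**

1. The target 24 is (8R)-8-nonyl-1,5,9,13-tetraazacycloheptadecan-6-one: one 17-membered ring (N1, N5, C6=O, C8 bearing nonyl, N9, N13, tetramethylene C14–C17 back to N1) and one stereocentre (C8, R).
2. The ring is formed last, at N13–C14. That bond is opened to a primary amine (N13) and an aldehyde (C14), and the aldehyde is taken back to an N1-allyl group plus CO, so acyclic amide 19, CO and hydride give the whole ring skeleton in one pot.
3. Enabling feature: the 1,3-diamine N9–C10–C11–C12–N13 that flanks the new bond. It captures C14 as a temporary six-membered hexahydropyrimidine ring (N9, C10, C11, C12, N13, C14), which drives the macrocyclisation and is opened again by hydride so that only N13–C14 remains.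
4. Precursor 19 comes from three pieces: the C8 stereocentre from decanal and methyl acetate (Mannich addition to a tert-butanesulfinyl imine), the amide N5–C6 by coupling with N-Boc-N-allylpropane-1,3-diamine 5, and N9–C10 by reductive amination with 3-phthalimidopropanal.
5. Order of ring formation: 17-membered ring and transient six-membered aminal in step 10; the end game is removal of the single Boc group on N1.

Key step: step 10

Remark: compounds 1, 2, 6, 7, 9 and 16 and all reagents are taken as commercial; the ring locants of 24 are also used for the corresponding atoms of open-chain intermediates.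

**Route**

Step 1
Reactants: 1 tert-butyl allylcarbamate; 2 N-(3-bromopropyl)phthalimide
Product: 4 tert-butyl allyl[3-(1,3-dioxoisoindolin-2-yl)propyl]carbamate, via sodium carbamate salt 3 (not isolated)
Conditions: NaH, DMF, 0 °C; then 2, Bu4NI (cat.), 0 °C to rt
Reagents that add atoms: none
Why: SN2 N-alkylation of the sodium carbamate at the primary bromide should be clean because the Boc NH is the only acidic site and the imide is inert to this anion at or below room temperature; no stereocentre is involved.

Step 2
Reactants: 4 tert-butyl allyl[3-(1,3-dioxoisoindolin-2-yl)propyl]carbamate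
Product: 5 tert-butyl allyl(3-aminopropyl)carbamate
Conditions: MeNH2 (33% in EtOH), rt to 50 °C
Reagents that add atoms: none
Why: Aminolysis of the phthalimide (Gabriel-type deprotection with methylamine) should free the primary amine and leave carbamate and alkene untouched; methylamine is used instead of hydrazine so that no diimide can reduce the allyl group.

Step 3
Reactants: 6 decanal; 7 (R)-2-methylpropane-2-sulfinamide
Product: 8 (R,E)-N-decylidene-2-methylpropane-2-sulfinamide
Conditions: CuSO4 (anhydrous), CH2Cl2, rt
Reagents that add atoms: none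
Why: Dehydrative condensation of an enolisable aldehyde with tert-butanesulfinamide over CuSO4 is the standard sulfinimine formation and should give the E-imine only; the sulfur stereocentre comes from reagent 7.

Step 4
Reactants: 8 (R,E)-N-decylidene-2-methylpropane-2-sulfinamide; 9 methyl acetate
Product: 12 methyl (3R)-3-{[(R)-tert-butylsulfinyl]amino}dodecanoate, via lithium enolate 10 (not isolated), via titanium enolate 11 (not isolated)
Conditions: LiN(iPr)2, THF, −78 °C; ClTi(OiPr)3; then 8, −78 °C; aq. NH4Cl
Reagents that add atoms: none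
Why: Mannich-type addition of a titanium ester enolate to an N-tert-butanesulfinyl aldimine; in the chair-like six-membered transition state titanium binds the imine nitrogen and the sulfinyl oxygen, so the enolate should attack the Si face anti to the tert-butyl group and set C3 (the later C8) as R.

Step 5
Reactants: 12 methyl (3R)-3-{[(R)-tert-butylsulfinyl]amino}dodecanoate
Product: 13 (3R)-3-{[(R)-tert-butylsulfinyl]amino}dodecanoic acid
Conditions: LiOH·H2O, THF/MeOH/H2O, 0 °C to rt; then 1 M HCl to pH 4, 0 °C
Reagents that add atoms: lithium hydroxide, [Li+].[OH-]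
Why: Saponification of the methyl ester; the sulfinamide is stable to hydroxide and to brief acidification to pH 4, and the stereocentre is β to the carbonyl and cannot epimerise by enolisation.

Step 6
Reactants: 13 (3R)-3-{[(R)-tert-butylsulfinyl]amino}dodecanoic acid; 5 tert-butyl allyl(3-aminopropyl)carbamate
Product: 14 tert-butyl allyl{3-[(3R)-3-{[(R)-tert-butylsulfinyl]amino}dodecanoylamino]propyl}carbamate
Conditions: DCC, HOBt, CH2Cl2, 0 °C to rt
Reagents that add atoms: none
Why: Carbodiimide/HOBt amide coupling; the sulfinamide NH is not acylated and acts as the nitrogen protecting group, so the primary amine of 5 should be the only nucleophile.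

Step 7
Reactants: 14 tert-butyl allyl{3-[(3R)-3-{[(R)-tert-butylsulfinyl]amino}dodecanoylamino]propyl}carbamate
Product: 15 tert-butyl allyl{3-[(3R)-3-aminododecanoylamino]propyl}carbamate
Conditions: HCl (4 M in dioxane, 2 equiv), MeOH, 0 °C, 30 min; then 1 M NaOH
Reagents that add atoms: none
Why: Acidolysis of the sulfinamide S–N bond by HCl in methanol is far faster at 0 °C than cleavage of a tert-butyl carbamate, so a limited amount of acid and a short time should free the C8 amine and keep the Boc group on N1.

Step 8
Reactants: 15 tert-butyl allyl{3-[(3R)-3-aminododecanoylamino]propyl}carbamate; 16 3-phthalimidopropanal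
Product: 18 tert-butyl allyl{3-[(3R)-3-{[3-(1,3-dioxoisoindolin-2-yl)propyl]amino}dodecanoylamino]propyl}carbamate, via aldimine 17 (not isolated)
Conditions: NaBH(OAc)3, AcOH (1 equiv), ClCH2CH2Cl, rt
Reagents that add atoms: none
Why: Direct reductive amination through aldimine 17 with NaBH(OAc)3; the α-branched amine should stop after one alkylation, and the reagent does not touch imide, carbamate, amide or alkene.

Step 9
Reactants: 18 tert-butyl allyl{3-[(3R)-3-{[3-(1,3-dioxoisoindolin-2-yl)propyl]amino}dodecanoylamino]propyl}carbamate
Product: 19 tert-butyl allyl{3-[(3R)-3-[(3-aminopropyl)amino]dodecanoylamino]propyl}carbamate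
Conditions: MeNH2 (33% in EtOH), rt to 45 °C
Reagents that add atoms: none
Why: The same Gabriel-type aminolysis as in step 2 should unmask the primary amine N13 and so complete the free 1,3-diamine N9/N13 needed for the key step; Boc, amide and alkene are inert to methylamine.

Step 10
Reactants: 19 tert-butyl allyl{3-[(3R)-3-[(3-aminopropyl)amino]dodecanoylamino]propyl}carbamate
Product: 23 tert-butyl (8R)-8-nonyl-6-oxo-1,5,9,13-tetraazacycloheptadecane-1-carboxylate, via aldehyde 20 (not isolated), via macrocyclic aldimine 21 (not isolated), via bicyclic aminal 22 (not isolated)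
Conditions: Rh(acac)(CO)2 (5 mol %), Xantphos (10 mol %), CO/H2 (1:1, 20 bar), toluene (0.002 M), 80 °C; vent; NaBH4, MeOH, 0 °C to rt
Reagents that add atoms: carbon monoxide, [C-]#[O+]
Why: Rh–H adds to the N-allyl carbamate with the wide-bite-angle diphosphine steering rhodium to the terminal carbon, CO insertion and hydrogenolysis give linear aldehyde 20 (C14 is the CO carbon), the primary amine N13 condenses with it to close the 17-membered ring as aldimine 21 (17-exo-trig addition to C=O, then loss of water), and N9 adds to the C=N to form the six-membered hexahydropyrimidine 22 (6-endo-trig). The closest known reaction types are tandem hydroformylation/reductive amination (hydroaminomethylation), which has been used to close aza-macrocycles, and the reductive mono-alkylation of N-alkylpropane-1,3-diamines by way of 2-substituted hexahydropyrimidines. All condensation steps are reversible, so at 0.002 M oligomeric imines can revert and funnel into the unstrained intramolecular aminal, which acts as the thermodynamic sink of the macrocyclisation. NaBH4 then reduces the ring-opened tautomer of 22, and since only N13 can form a neutral C=N (opening toward N9 would need an iminium ion, which is not available without acid), hydride should be delivered to C14 with the N13–C14 bond kept and the N9–C14 bond given up. The only new stereocentre, the aminal carbon C14 of 22, is formed without control and is erased on reduction, while C8 is remote from every reacting atom. The step needs linear over branched hydroformylation (secured by Xantphos and by the fully substituted carbamate nitrogen, which cannot trap the aldehyde), ring closure over oligomerisation (dilution plus the 1,3-diamine trap) and alkylation of N13 over N9 (secured by the imine/aminal tautomerism just described).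

Step 11
Reactants: 23 tert-butyl (8R)-8-nonyl-6-oxo-1,5,9,13-tetraazacycloheptadecane-1-carboxylate
Product: 24 (8R)-8-nonyl-1,5,9,13-tetraazacycloheptadecan-6-one
Conditions: HCl (4 M in dioxane), CH2Cl2, rt; then 2 M NaOH
Reagents that add atoms: none
Why: Acidolytic Boc cleavage (loss of the tert-butyl cation as isobutene, then decarboxylation) should free N1; lactam, amines and the C8 stereocentre are not affected, and the base wash gives the free tetraamine.

**Compound list**

1 | tert-butyl allylcarbamate | C=CCNC(=O)OC(C)(C)C | starting material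
2 | N-(3-bromopropyl)phthalimide | BrCCCN1C(=O)c2ccccc2C1=O | starting material
3 | sodium allyl(tert-butoxycarbonyl)azanide (sodium salt of 1) | [Na+].C=CC[N-]C(=O)OC(C)(C)C | intermediate
4 | tert-butyl allyl[3-(1,3-dioxoisoindolin-2-yl)propyl]carbamate | C=CCN(CCCN1C(=O)c2ccccc2C1=O)C(=O)OC(C)(C)C | intermediate
5 | tert-butyl allyl(3-aminopropyl)carbamate | C=CCN(CCCN)C(=O)OC(C)(C)C | intermediate
6 | decanal | CCCCCCCCCC=O | starting material
7 | (R)-2-methylpropane-2-sulfinamide | CC(C)(C)[S@@](=O)N | starting material
8 | (R,E)-N-decylidene-2-methylpropane-2-sulfinamide | CCCCCCCCC/C=N/[S@](=O)C(C)(C)C | intermediate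
9 | methyl acetate | COC(C)=O | starting material
10 | lithium 1-methoxyethenolate (lithium enolate of 9) | [Li+].C=C([O-])OC | intermediate
11 | (1-methoxyethenyloxy)triisopropoxytitanium (titanium enolate of 9) | C=C(OC)O[Ti](OC(C)C)(OC(C)C)OC(C)C | intermediate
12 | methyl (3R)-3-{[(R)-tert-butylsulfinyl]amino}dodecanoate | CCCCCCCCC[C@H](CC(=O)OC)N[S@](=O)C(C)(C)C | intermediate
13 | (3R)-3-{[(R)-tert-butylsulfinyl]amino}dodecanoic acid | CCCCCCCCC[C@H](CC(=O)O)N[S@](=O)C(C)(C)C | intermediate
14 | tert-butyl allyl{3-[(3R)-3-{[(R)-tert-butylsulfinyl]amino}dodecanoylamino]propyl}carbamate | CCCCCCCCC[C@H](CC(=O)NCCCN(CC=C)C(=O)OC(C)(C)C)N[S@](=O)C(C)(C)C | intermediate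
15 | tert-butyl allyl{3-[(3R)-3-aminododecanoylamino]propyl}carbamate | CCCCCCCCC[C@H](CC(=O)NCCCN(CC=C)C(=O)OC(C)(C)C)N | intermediate
16 | 3-phthalimidopropanal [3-(1,3-dioxoisoindolin-2-yl)propanal] | O=CCCN1C(=O)c2ccccc2C1=O | starting material
17 | E-aldimine of 15 with 16 | CCCCCCCCC[C@H](CC(=O)NCCCN(CC=C)C(=O)OC(C)(C)C)/N=C/CCN1C(=O)c2ccccc2C1=O | intermediate
18 | tert-butyl allyl{3-[(3R)-3-{[3-(1,3-dioxoisoindolin-2-yl)propyl]amino}dodecanoylamino]propyl}carbamate | CCCCCCCCC[C@H](CC(=O)NCCCN(CC=C)C(=O)OC(C)(C)C)NCCCN1C(=O)c2ccccc2C1=O | intermediate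
19 | tert-butyl allyl{3-[(3R)-3-[(3-aminopropyl)amino]dodecanoylamino]propyl}carbamate | CCCCCCCCC[C@H](CC(=O)NCCCN(CC=C)C(=O)OC(C)(C)C)NCCCN | intermediate
20 | tert-butyl {3-[(3R)-3-[(3-aminopropyl)amino]dodecanoylamino]propyl}(4-oxobutyl)carbamate | CCCCCCCCC[C@H](CC(=O)NCCCN(CCCC=O)C(=O)OC(C)(C)C)NCCCN | intermediate
21 | tert-butyl (8R,13E)-8-nonyl-6-oxo-1,5,9,13-tetraazacycloheptadec-13-ene-1-carboxylate | CCCCCCCCC[C@@H]1CC(=O)NCCCN(C(=O)OC(C)(C)C)CCC/C=N/CCCN1 | intermediate
22 | bicyclic aminal: 23 with an additional N9–C14 bond (hexahydropyrimidine ring N9, C10, C11, C12, N13, C14; C14 as a mixture of both configurations) | CCCCCCCCC[C@@H]1CC(=O)NCCCN(C(=O)OC(C)(C)C)CCCC2NCCCN12 | intermediate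
23 | tert-butyl (8R)-8-nonyl-6-oxo-1,5,9,13-tetraazacycloheptadecane-1-carboxylate | CCCCCCCCC[C@@H]1CC(=O)NCCCN(C(=O)OC(C)(C)C)CCCCNCCCN1 | intermediate
24 | (8R)-8-nonyl-1,5,9,13-tetraazacycloheptadecan-6-one | CCCCCCCCC[C@@H]1CC(=O)NCCCNCCCCNCCCN1 | target

**Step count and risks**

Total step count: 11. Longest linear sequence: 9 steps (steps 3 to 11, from decanal); amine 5 (steps 1 and 2) joins at step 6.

Steps most likely to fail:

1. Step 10. The free, chelating 1,3-diamine may slow the rhodium catalyst, intermolecular imine or aminal formation may outrun ring closure, or the aminal may open toward N9 during reduction so that hydride alkylates the wrong nitrogen. The fallback sets out from 18 and comes back at 24. It gives up the aminal template and masks N9, so that N13 is the only nitrogen able to condense. Boc2O with Et3N in CH2Cl2 at 40 °C should convert 18 into the N9-Boc phthalimide F1, and methylamine in EtOH should then free the N9-Boc primary amine F2. Hydroaminomethylation of F2 with Rh(acac)(CO)2/Xantphos under CO/H2 (1:5, 60 bar) in toluene at 0.002 M and 110 °C should give the aldehyde F3, which closes to the macrocyclic aldimine F4 and is hydrogenated in the same pot to the 1,9-bis-Boc macrocycle F5. HCl in dioxane, then NaOH, should remove both carbamates and give 24.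

2. Step 7. The acid needed for S–N cleavage may also remove part of the Boc group on N1. The fallback sets out from 13 and comes back at 15. It changes the nitrogen protecting group before the Boc-bearing amine is introduced. HCl in dioxane followed by water should cleave the sulfinyl group of 13 and give (3R)-3-aminododecanoic acid F6. Fmoc-OSu with NaHCO3 in dioxane/water should give the N-Fmoc acid F7, and DCC/HOBt coupling with 5 the N-Fmoc amide F8. Piperidine in DMF, to which the Boc group is inert, should then give 15.

3. Step 8. The primary amine may be alkylated twice, or aldehyde 16 may lose phthalimide by β-elimination before the imine is reduced. The fallback sets out from 15 and comes back at 18. It replaces the reductive amination by sulfonamide mono-alkylation (Fukuyama amine synthesis). 2-Nitrobenzenesulfonyl chloride with Et3N in CH2Cl2 should give the nosyl amide F9. Alkylation with bromide 2 (K2CO3, DMF, 60 °C) should give the N-alkylated nosyl amide F10, and PhSH with K2CO3 in MeCN should remove the nosyl group to give 18.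

**Further compounds**

F1 | step 10 | tert-butyl allyl{3-[(3R)-3-{(tert-butoxycarbonyl)[3-(1,3-dioxoisoindolin-2-yl)propyl]amino}dodecanoylamino]propyl}carbamate | CCCCCCCCC[C@H](CC(=O)NCCCN(CC=C)C(=O)OC(C)(C)C)N(CCCN1C(=O)c2ccccc2C1=O)C(=O)OC(C)(C)C
F2 | step 10 | tert-butyl allyl{3-[(3R)-3-[(3-aminopropyl)(tert-butoxycarbonyl)amino]dodecanoylamino]propyl}carbamate | CCCCCCCCC[C@H](CC(=O)NCCCN(CC=C)C(=O)OC(C)(C)C)N(CCCN)C(=O)OC(C)(C)C
F3 | step 10 | tert-butyl {3-[(3R)-3-[(3-aminopropyl)(tert-butoxycarbonyl)amino]dodecanoylamino]propyl}(4-oxobutyl)carbamate | CCCCCCCCC[C@H](CC(=O)NCCCN(CCCC=O)C(=O)OC(C)(C)C)N(CCCN)C(=O)OC(C)(C)C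
F4 | step 10 | di-tert-butyl (8R,13E)-8-nonyl-6-oxo-1,5,9,13-tetraazacycloheptadec-13-ene-1,9-dicarboxylate | CCCCCCCCC[C@@H]1CC(=O)NCCCN(C(=O)OC(C)(C)C)CCC/C=N/CCCN1C(=O)OC(C)(C)C
F5 | step 10 | di-tert-butyl (8R)-8-nonyl-6-oxo-1,5,9,13-tetraazacycloheptadecane-1,9-dicarboxylate | CCCCCCCCC[C@@H]1CC(=O)NCCCN(C(=O)OC(C)(C)C)CCCCNCCCN1C(=O)OC(C)(C)C
F6 | step 7 | (3R)-3-aminododecanoic acid | CCCCCCCCC[C@H](CC(=O)O)N
F7 | step 7 | (3R)-3-{[(9H-fluoren-9-ylmethoxy)carbonyl]amino}dodecanoic acid | CCCCCCCCC[C@H](CC(=O)O)NC(=O)OCC1c2ccccc2-c2ccccc12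
F8 | step 7 | tert-butyl allyl{3-[(3R)-3-{[(9H-fluoren-9-ylmethoxy)carbonyl]amino}dodecanoylamino]propyl}carbamate | CCCCCCCCC[C@H](CC(=O)NCCCN(CC=C)C(=O)OC(C)(C)C)NC(=O)OCC1c2ccccc2-c2ccccc12
F9 | step 8 | tert-butyl allyl{3-[(3R)-3-{[(2-nitrophenyl)sulfonyl]amino}dodecanoylamino]propyl}carbamate | CCCCCCCCC[C@H](CC(=O)NCCCN(CC=C)C(=O)OC(C)(C)C)NS(=O)(=O)c1ccccc1[N+](=O)[O-]
F10 | step 8 | tert-butyl allyl{3-[(3R)-3-{[3-(1,3-dioxoisoindolin-2-yl)propyl][(2-nitrophenyl)sulfonyl]amino}dodecanoylamino]propyl}carbamate | CCCCCCCCC[C@H](CC(=O)NCCCN(CC=C)C(=O)OC(C)(C)C)N(CCCN1C(=O)c2ccccc2C1=O)S(=O)(=O)c1ccccc1[N+](=O)[O-]
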